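Ring A is opened at the C2–C3 bond (eudesmane numbering), which turns the C1–OH/C2/C3–O array into an aldol retron and the target into an elemane-type 2,3-seco-eudesmane. In the key step the methyl group of a C10 acetyl unit, the only enolisable position because C10 is quaternary, adds as its lithium enolate to a non-enolisable C3 enal carbonyl held on C5. This closes ring A with the C4(15) methylene and both oxygens in place and sets C3. The keto-enal precursor, a trans-1-acetyl-1-methyl-2-(1-formylvinyl)cyclohexane carrying the isopropyl and silyloxy groups, is built from (R)-carvone by two trans-selective cuprate additions.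

Key step: step 11

Remark: eudesmane locants C1–C15 are used for all intermediates, β is the face of the C10 methyl group and α the opposite face.

Step 1
Reactants: 1 (R)-(−)-carvone
Product: 2 (R)-carvotanacetone
Conditions: H2 (1 atm), RhCl(PPh3)3 (2 mol%), benzene, rt
Reagents that add atoms: none
Why: Homogeneous hydrogenation with RhCl(PPh3)3 should reduce the unhindered 1,1-disubstituted isopropenyl alkene and leave the trisubstituted conjugated enone, so the C7 stereocentre of carvone is carried over unchanged.

Step 2
Reactants: 2 (R)-carvotanacetone; 3 (1,3-dioxolan-2-ylmethyl)magnesium bromide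
Product: 5 enol triflate of the 1,4-adduct (C5 side chain β trans to C7 isopropyl α), via bromomagnesium enolate 4 (not isolated)
Conditions: CuBr·SMe2 (10 mol%), THF, −40 °C; then PhNTf2, DMPU, −40 °C → rt
Reagents that add atoms: N-phenylbis(trifluoromethanesulfonimide), O=S(=O)(N(c1ccccc1)S(=O)(=O)C(F)(F)F)C(F)(F)F
Why: Copper-catalysed conjugate addition of the Grignard reagent should occur axially on the enone face anti to the C7 isopropyl group (trans addition, as for 5-substituted cyclohexenones), which sets C5, and O-triflation of the regiodefined magnesium enolate fixes the double bond at C9=C10.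

Step 3
Reactants: 5 enol triflate
Product: 6 trisubstituted alkene (C9=C10) with the 5β acetal side chain and 7α isopropyl group
Conditions: Pd(OAc)2 (5 mol%), PPh3 (10 mol%), HCO2H, n-Bu3N, DMF, 60 °C
Reagents that add atoms: none
Why: Palladium-catalysed formate hydrogenolysis of the enol triflate (oxidative addition to zerovalent palladium, formate exchange, decarboxylation, reductive elimination) should replace OTf by H without moving the alkene or touching a stereocentre.

Step 4
Reactants: 6 trisubstituted alkene
Product: 7 4,6-trans enone (C8 ketone with C9=C10; 5β side chain and 7α isopropyl)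
Conditions: CrO3, 3,5-dimethylpyrazole, CH2Cl2, −20 °C
Reagents that add atoms: chromium trioxide, O=[Cr](=O)=O
Why: Allylic C–H oxidation with the CrO3–3,5-dimethylpyrazole complex should attack the ring CH2 (C8) next to the CH terminus of the trisubstituted alkene, as 1-methylcyclohexene gives 3-methylcyclohexenone, which places the carbonyl where C10 becomes a β-carbon and C7 becomes epimerisable.

Step 5
Reactants: 7 4,6-trans enone; 8 vinylmagnesium bromide
Product: 11 ketone with quaternary C10 (10β-methyl 10α-vinyl 5β side chain 7β-isopropyl), via enol silane 9 (not isolated), via C7-epimeric ketone 10 (not isolated)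
Conditions: CH2=CHMgBr, CuBr·SMe2 (10 mol%), Me3SiCl, DMPU, THF, −78 → −40 °C; then K2CO3, MeOH, rt
Reagents that add atoms: none
Why: Me3SiCl-accelerated copper-catalysed conjugate addition should deliver vinyl axially to C10 anti to the pseudo-axial C5 side chain of the 4,6-trans enone (its C7 isopropyl group is equatorial in that half-chair), which sets the quaternary centre with vinyl α and methyl β, and K2CO3/MeOH then cleaves enol silane 9 and equilibrates C7 of ketone 10 through the enolate to the isomer 11 in which only the methyl group is axial.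

Step 6
Reactants: 11 ketone
Product: 12 8α-alcohol (equatorial hydroxyl trans to the 7β-isopropyl group)
Conditions: Li, NH3(l), t-BuOH, THF, −78 → −33 °C; NH4Cl
Reagents that add atoms: none
Why: Dissolving-metal reduction of the ketone proceeds under thermodynamic control through the ketyl and should give the equatorial 8α alcohol, the epimer that avoids a 1,3-diaxial contact with the axial C10 methyl group, while the acetal and the isolated vinyl group are inert.

Step 7
Reactants: 12 8α-alcohol
Product: 13 8α-tert-butyldimethylsilyl ether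
Conditions: TBSCl, imidazole, DMAP (cat.), DMF, 45 °C
Reagents that add atoms: tert-butyldimethylsilyl chloride, CC(C)(C)[Si](C)(C)Cl
Why: Imidazole-promoted silyl ether formation masks O8 for the aldol, reduction and Mitsunobu steps, and the group leaves together with the phenol ethers at the end.

Step 8
Reactants: 13 silyl ether acetal
Product: 14 aldehyde (C5–CH2–CHO)
Conditions: PPTS (cat.), acetone/H2O (5:1), 55 °C
Reagents that add atoms: water, O
Why: Mild acid-catalysed acetal hydrolysis should free the aldehyde without cleaving the hindered secondary silyl ether.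

Step 9
Reactants: 14 aldehyde
Product: 15 enal (C5–C(=CH2)–CHO)
Conditions: 37% aq. CH2O, pyrrolidine (10 mol%), EtCO2H (10 mol%), i-PrOH, 45 °C
Reagents that add atoms: formaldehyde, C=O
Why: Amine-catalysed α-methylenation (Mannich condensation of the enamine with formaldehyde, then β-elimination of the amine) should convert the CH2CHO chain into the 2-substituted acrolein that carries C15, C4 and C3.

Step 10
Reactants: 15 enal
Product: 16 keto-enal (C10 acetyl and C5 1-formylvinyl groups trans)
Conditions: PdCl2 (10 mol%), CuCl (30 mol%), O2 (1 atm), DMF/H2O (7:1), rt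
Reagents that add atoms: water, O
Why: Tsuji–Wacker oxidation should hydrate the monosubstituted vinyl group with Markovnikov regiochemistry to the methyl ketone (O2 and CuCl reoxidise palladium), while the electron-poor 1,1-disubstituted enal alkene is not oxidised.

Step 11
Reactants: 16 keto-enal
Product: 18 3α-hydroxy-8α-silyloxy-eudesm-4(15)-en-1-one, via lithium enolate 17 (not isolated)
Conditions: LiN(SiMe3)2 (1.1 equiv), THF (0.01 M, slow addition of 16), −78 °C; AcOH, −78 °C
Reagents that add atoms: none
Why: Deprotonation can occur only at the acetyl methyl group (C2), because C10 is quaternary and the enal has no α-hydrogen, and the lithium enolate 17 adds to the C3 aldehyde in an intramolecular aldol addition that forms the C2–C3 bond. The closure is a 6-(enolendo)-exo-trig cyclisation, the mode of the ketol-forming step of a Robinson annulation, and the trans-diequatorial placement of the acetyl and acrolein groups on the cyclohexane makes the new ring A trans-fused to ring B. The new C3 stereocentre is controlled by lithium chelation: only a carbonyl oxygen that is gauche to C1 (pseudo-axial on the forming chair, α face) can bridge to the enolate oxygen through lithium, and this arrangement also keeps the enal close to its preferred s-trans geometry, so the axial 3α alcohol is expected. The step needs 1,2- rather than 1,4-addition and no β-elimination: the lithium enolate should add to the carbonyl carbon under kinetic control at −78 °C, and the cold acetic acid quench should stop retro-aldol, conjugate closure onto C15 and dehydration.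

Step 12
Reactants: 18 3α-hydroxy ketone
Product: 19 8α-silyloxy-eudesm-4(15)-ene-1β,3α-diol
Conditions: Me4NBH(OAc)3, MeCN/AcOH (1:1), −30 °C
Reagents that add atoms: none
Why: In this Evans–Saksena hydroxyl-directed reduction the axial 3α alkoxyborohydride delivers hydride intramolecularly to the α face of the C1 ketone, the face also preferred for axial attack anti to the C10 methyl group, which should give the equatorial 1β alcohol (1,3-anti diol).

Step 13
Reactants: 20 caffeic acid
Product: 22 (E)-3-[3,4-bis(tert-butyldimethylsilyloxy)phenyl]prop-2-enoic acid, via tris-silyl derivative 21 (not isolated)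
Conditions: TBSCl (3.3 equiv), imidazole, DMF, rt; then AcOH/THF/H2O (3:1:1), rt
Reagents that add atoms: tert-butyldimethylsilyl chloride, CC(C)(C)[Si](C)(C)Cl
Why: Exhaustive silylation followed by selective hydrolysis of the labile silyl ester should give the catechol-protected acid.

Step 14
Reactants: 19 1β,3α-diol; 22 bis-silylated caffeic acid
Product: 23 fully silylated 3β-caffeate (1β-hydroxy 8α-silyloxy)
Conditions: PPh3, DIAD, toluene, 0 °C → rt
Reagents that add atoms: none
Why: Mitsunobu esterification should activate only the axial allylic C3 hydroxyl (the C1 hydroxyl next to quaternary C10 is too hindered), and the carboxylate displaces it with SN2 inversion, so the ester arrives in the equatorial 3β configuration.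

Step 15
Reactants: 23 silylated ester
Product: 24 target, 1β,8α-dihydroxyeudesm-4(15)-en-3β-yl (E)-caffeate
Conditions: HF·pyridine, pyridine/THF, 0 °C → rt, under argon
Reagents that add atoms: none
Why: Fluoride-mediated desilylation under buffered acidic conditions should remove the two aryl silyl ethers and the alkyl silyl ether without hydrolysing or migrating the allylic cinnamate ester.

Compound list
1 | (R)-(−)-carvone, (5R)-2-methyl-5-(prop-1-en-2-yl)cyclohex-2-en-1-one | CC1=CC[C@H](CC1=O)C(C)=C | starting material
2 | (R)-carvotanacetone, (5R)-2-methyl-5-(propan-2-yl)cyclohex-2-en-1-one | CC1=CC[C@H](CC1=O)C(C)C | intermediate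
3 | (1,3-dioxolan-2-ylmethyl)magnesium bromide (THF solution) | Br[Mg]CC1OCCO1 | starting material
4 | bromomagnesium enolate of the 1,4-adduct (OMgBr on C9, C9=C10, C5 side chain β, C7 isopropyl α; not isolated) | CC1=C(O[Mg]Br)C[C@H](C(C)C)C[C@H]1CC2OCCO2 | intermediate
5 | 3-(1,3-dioxolan-2-ylmethyl)-2-methyl-5-(propan-2-yl)cyclohex-1-en-1-yl trifluoromethanesulfonate, side chain (C5 β) trans to isopropyl (C7 α) | CC1=C(OS(=O)(=O)C(F)(F)F)C[C@H](C(C)C)C[C@H]1CC2OCCO2 | intermediate
6 | 2-{[2-methyl-5-(propan-2-yl)cyclohex-2-en-1-yl]methyl}-1,3-dioxolane, ring substituents trans (C5 β, C7 α), C9=C10 alkene | CC1=CC[C@H](C(C)C)C[C@H]1CC2OCCO2 | intermediate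
7 | 4-(1,3-dioxolan-2-ylmethyl)-3-methyl-6-(propan-2-yl)cyclohex-2-en-1-one, 4,6-trans (C8 ketone, C5 side chain β, C7 isopropyl α) | CC1=CC(=O)[C@H](C(C)C)C[C@H]1CC2OCCO2 | intermediate
8 | vinylmagnesium bromide | C=C[Mg]Br | starting material
9 | trimethylsilyl enol ether (C8–OSiMe3, C8=C9) of the vinyl adduct; 10β-methyl, 10α-vinyl, 5β side chain, 7α-isopropyl (not isolated) | C[C@@]1(C=C)C=C(O[Si](C)(C)C)[C@H](C(C)C)C[C@H]1CC2OCCO2 | intermediate
10 | C7-epimeric ketone: 3-ethenyl-4-(1,3-dioxolan-2-ylmethyl)-3-methyl-6-(propan-2-yl)cyclohexan-1-one with 7α (axial) isopropyl (not isolated) | C[C@@]1(C=C)CC(=O)[C@H](C(C)C)C[C@H]1CC2OCCO2 | intermediate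
11 | 3-ethenyl-4-(1,3-dioxolan-2-ylmethyl)-3-methyl-6-(propan-2-yl)cyclohexan-1-one; 10β (axial) methyl, 10α vinyl, 5β side chain, 7β isopropyl (vinyl trans to side chain, side chain cis to isopropyl) | C[C@@]1(C=C)CC(=O)[C@@H](C(C)C)C[C@H]1CC2OCCO2 | intermediate
12 | the corresponding cyclohexan-1-ol with 8α (equatorial) hydroxyl, trans to the isopropyl group | C[C@@]1(C=C)C[C@H](O)[C@@H](C(C)C)C[C@H]1CC2OCCO2 | intermediate
13 | tert-butyldimethylsilyl ether of 12 | C[C@@]1(C=C)C[C@H](O[Si](C)(C)C(C)(C)C)[C@@H](C(C)C)C[C@H]1CC2OCCO2 | intermediate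
14 | 2-[8α-(TBSO)-7β-isopropyl-10β-methyl-10α-vinylcyclohex-5β-yl]acetaldehyde (ring B carbons C5–C10) | C[C@@]1(C=C)C[C@H](O[Si](C)(C)C(C)(C)C)[C@@H](C(C)C)C[C@H]1CC=O | intermediate
15 | 2-[8α-(TBSO)-7β-isopropyl-10β-methyl-10α-vinylcyclohex-5β-yl]prop-2-enal | C[C@@]1(C=C)C[C@H](O[Si](C)(C)C(C)(C)C)[C@@H](C(C)C)C[C@H]1C(=C)C=O | intermediate
16 | 2-[10α-acetyl-8α-(TBSO)-7β-isopropyl-10β-methylcyclohex-5β-yl]prop-2-enal (acetyl and 1-formylvinyl groups trans, both equatorial) | C[C@@]1(C(C)=O)C[C@H](O[Si](C)(C)C(C)(C)C)[C@@H](C(C)C)C[C@H]1C(=C)C=O | intermediate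
17 | lithium enolate of 16 (C1–OLi, C1=C2; not isolated) | C[C@@]1(C(=C)O[Li])C[C@H](O[Si](C)(C)C(C)(C)C)[C@@H](C(C)C)C[C@H]1C(=C)C=O | intermediate
18 | 8α-(tert-butyldimethylsilyloxy)-3α-hydroxyeudesm-4(15)-en-1-one (trans-decalin, 5α-H, 7β-isopropyl, 10β-methyl, axial 3-OH) | C=C1[C@H](O)CC(=O)[C@]2(C)C[C@H](O[Si](C)(C)C(C)(C)C)[C@@H](C(C)C)C[C@@H]12 | intermediate
19 | 8α-(tert-butyldimethylsilyloxy)eudesm-4(15)-ene-1β,3α-diol | C=C1[C@H](O)C[C@@H](O)[C@]2(C)C[C@H](O[Si](C)(C)C(C)(C)C)[C@@H](C(C)C)C[C@@H]12 | intermediate
20 | caffeic acid, (E)-3-(3,4-dihydroxyphenyl)prop-2-enoic acid | O=C(O)/C=C/c1ccc(O)c(O)c1 | starting material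
21 | tert-butyldimethylsilyl (E)-3-[3,4-bis(tert-butyldimethylsilyloxy)phenyl]prop-2-enoate (not isolated) | CC(C)(C)[Si](C)(C)OC(=O)/C=C/c1ccc(O[Si](C)(C)C(C)(C)C)c(O[Si](C)(C)C(C)(C)C)c1 | intermediate
22 | (E)-3-[3,4-bis(tert-butyldimethylsilyloxy)phenyl]prop-2-enoic acid | O=C(O)/C=C/c1ccc(O[Si](C)(C)C(C)(C)C)c(O[Si](C)(C)C(C)(C)C)c1 | intermediate
23 | 8α-(tert-butyldimethylsilyloxy)-1β-hydroxyeudesm-4(15)-en-3β-yl (E)-3-[3,4-bis(tert-butyldimethylsilyloxy)phenyl]prop-2-enoate | C=C1[C@@H](OC(=O)/C=C/c2ccc(O[Si](C)(C)C(C)(C)C)c(O[Si](C)(C)C(C)(C)C)c2)C[C@@H](O)[C@]2(C)C[C@H](O[Si](C)(C)C(C)(C)C)[C@@H](C(C)C)C[C@@H]12 | intermediate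
24 | CNP0264533.1, (1R,3S,5S,7R,8S,10R)-1β,8α-dihydroxyeudesm-4(15)-en-3β-yl (E)-3-(3,4-dihydroxyphenyl)prop-2-enoate | C=C1[C@@H](OC(=O)/C=C/c2ccc(O)c(O)c2)C[C@@H](O)[C@]2(C)C[C@H](O)[C@@H](C(C)C)C[C@@H]12 | target

Total step count: 15. Longest linear sequence: 14 steps (steps 1–12, 14 and 15; step 13 prepares the acid component).

Steps most likely to fail

Step 11 (aldol ring closure). What may go wrong: conjugate attack of the enolate on C15 instead of the carbonyl carbon, retro-aldol or β-elimination of the lithium aldolate to the cross-conjugated dienone before the quench, and loss of facial control through a non-chelated transition state. Fallback: a reductive chromium Reformatsky closure that needs no base. It sets out from 15. Bromohydration of the vinyl group (N-bromosuccinimide, THF/H2O, 0 °C) should give the bromohydrin F1, and Dess–Martin oxidation should give the α-bromo ketone F2. CrCl2 with LiI (cat.) in THF at rt should then turn F2 into a chromium enolate that adds only to the aldehyde carbonyl through the same chelated arrangement. The route is rejoined at 18.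

Step 14 (Mitsunobu esterification). What may go wrong: anti-elimination of the activated axial C3 oxygen with the axial C2 hydrogen to the 2,4(15)-diene, or SN2′ attack of the carboxylate at C15 with a shift of the double bond into the ring. Fallback: invert C3 by oxidation and reduction, then acylate with retention. It sets out from 19. MnO2 (CH2Cl2, rt) should oxidise only the allylic C3 alcohol to the 4(15)-en-3-one F3. Luche reduction (NaBH4, CeCl3·7H2O, MeOH, −78 °C; axial hydride delivery) should give the diequatorial 1β,3β-diol F4. Steglich-type coupling of F4 with 22 (EDC·HCl, DMAP, CH2Cl2, 0 °C) at the less hindered allylic hydroxyl rejoins the route at 23.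

Step 4 (allylic oxidation). What may go wrong: hydrogen abstraction at the tertiary C5–H or at the C10 methyl group instead of C8, giving regioisomeric enones, and partial epimerisation at C7 of the product before step 5. Fallback: bring the oxygen to C8 by an epoxide-based 1,3-transposition instead of C–H oxidation. It sets out from 6. 3-Chloroperoxybenzoic acid (CH2Cl2, 0 °C) should give the 9α,10α-epoxide F5. PhSeNa (from PhSeSePh and NaBH4, EtOH) should open it at C9 to the hydroxy selenide F6. H2O2 should eliminate the selenoxide towards C8 to the tertiary allylic alcohol F7. Pyridinium chlorochromate (CH2Cl2, rt) should convert F7 by Babler–Dauben oxidative transposition into 7, where the route is rejoined.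

Further compounds
F1 | step 11 | bromohydrin of 15 (C1 carbinol as epimer mixture, C2 bromide) | C[C@@]1(C(O)CBr)C[C@H](O[Si](C)(C)C(C)(C)C)[C@@H](C(C)C)C[C@H]1C(=C)C=O
F2 | step 11 | α-bromo ketone (C10 bromoacetyl analogue of 16) | C[C@@]1(C(=O)CBr)C[C@H](O[Si](C)(C)C(C)(C)C)[C@@H](C(C)C)C[C@H]1C(=C)C=O
F3 | step 14 | 8α-(tert-butyldimethylsilyloxy)-1β-hydroxyeudesm-4(15)-en-3-one | C=C1C(=O)C[C@@H](O)[C@]2(C)C[C@H](O[Si](C)(C)C(C)(C)C)[C@@H](C(C)C)C[C@@H]12
F4 | step 14 | 8α-(tert-butyldimethylsilyloxy)eudesm-4(15)-ene-1β,3β-diol | C=C1[C@@H](O)C[C@@H](O)[C@]2(C)C[C@H](O[Si](C)(C)C(C)(C)C)[C@@H](C(C)C)C[C@@H]12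
F5 | step 4 | 9α,10α-epoxide of 6 | C[C@@]12O[C@@H]1C[C@H](C(C)C)C[C@H]2CC1OCCO1
F6 | step 4 | 10α-hydroxy-9β-phenylselanyl derivative of 6 | C[C@@]1(O)[C@@H]([Se]c2ccccc2)C[C@H](C(C)C)C[C@H]1CC3OCCO3
F7 | step 4 | tertiary allylic alcohol (10α-hydroxy, C8=C9 alkene) | C[C@@]1(O)C=C[C@H](C(C)C)C[C@H]1CC2OCCO2
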